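**Retrosynthetic overview**
1. Structural feature: in ring A the neighbouring carbons C8a and C4a carry O1 and the C4 carbonyl, and the C5 oxygen sits beside C4a (C7 oxygen meta to it). These two carbons are read as the triple bond of a 3,5-dioxygenated benzyne that takes up the oxygen and the acyl carbon of a carboxylic acid.
2. Endgame: the three phenolic MOM ethers come off last. Before that the C9–O ester is cut (Mitsunobu with free p-coumaric acid on the C7,C9-diol released from its acetonide, with all flavone and guaiacyl phenols still masked).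
3. Key disconnection: O1–C8a, C4–C4a and O1–C2 of ring C, leading back to a silylaryl triflate (ring A, from phloroglucinol) and a ring-B arylpropiolic acid that already carries the protected side chain.
4. The propiolic acid comes from the aryl bromide (Sonogashira, desilylation, CO2). C8 is set by an Evans syn aldol of the aryloxyacetyl imide with O-MOM-vanillin, and C7 is then inverted by a Mitsunobu reaction.
5. Ring order: rings A and B, the guaiacyl ring and the coumaroyl ring are bought. The temporary 1,3-dioxane is closed first (step 13), and ring C is the only skeletal ring formed (step 17).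

Key step: step 17

Remark: the side chain is numbered C7 (benzylic carbinol), C8 (aryloxy carbon) and C9 (CH2O); the SMILES reads (7R,8S), the erythro (anti) series, and because anti-selective auxiliary aldols are not established for aryloxyacetyl imides, the reliable syn aldol is used and C7 is inverted afterwards.

**Step 1**
Reactants: 1 phloroglucinol
Product: 2 3,5-bis(methoxymethoxy)phenol
Conditions: MOMCl (2.0 equiv), i-Pr2NEt (2.2 equiv), THF–DMF, 0 °C → rt
Reagents that add atoms: chloromethyl methyl ether (MOMCl), COCCl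
Why: Williamson-type O-alkylation with a reactive alpha-chloro ether, in which two equivalents of MOMCl should favour the bis-ether statistically, and the mono- and tris-ethers can be separated by chromatography and recycled.

**Step 2**
Reactants: 2 3,5-bis(methoxymethoxy)phenol
Product: 3 2-bromo-3,5-bis(methoxymethoxy)phenol
Conditions: NBS (1.0 equiv), CH2Cl2, −78 °C → 0 °C
Reagents that add atoms: N-bromosuccinimide, O=C1CCC(=O)N1Br
Why: Electrophilic aromatic bromination in which the free hydroxyl is the strongest donor and hydrogen-bonds to NBS, so bromine should enter ortho to it at C2 (equivalent to C6) rather than at C4, which is crowded by two MOM ethers.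

**Step 3**
Reactants: 3 2-bromo-3,5-bis(methoxymethoxy)phenol
Product: 4 [2-bromo-3,5-bis(methoxymethoxy)phenoxy]trimethylsilane
Conditions: (Me3Si)2NH, THF, 65 °C; volatiles removed in vacuo
Reagents that add atoms: hexamethyldisilazane, C[Si](C)(C)N[Si](C)(C)C
Why: O-silylation of a phenol with HMDS needs neither added acid nor base and releases only ammonia, so the MOM ethers and the aryl bromide stay untouched.

**Step 4**
Reactants: 4 [2-bromo-3,5-bis(methoxymethoxy)phenoxy]trimethylsilane
Product: 6 3,5-bis(methoxymethoxy)-2-(trimethylsilyl)phenyl trifluoromethanesulfonate, via lithium 2-silylphenoxide 5 (not isolated)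
Conditions: n-BuLi (1.1 equiv), THF, −78 °C; Tf2O (1.2 equiv), −78 °C → 0 °C; chromatography on Et3N-washed silica
Reagents that add atoms: trifluoromethanesulfonic anhydride, O=S(=O)(OS(=O)(=O)C(F)(F)F)C(F)(F)F
Why: Bromine–lithium exchange followed by a retro-Brook 1,3-shift of silicon from oxygen to carbon should give phenoxide 5, which Tf2O traps, the standard way to 2-silylaryl triflates, helped here by the MOM oxygen beside the lithiated carbon.

**Step 5**
Reactants: 7 4-bromo-2,6-dimethoxyphenol; 8 bromoacetic acid
Product: 9 2-(4-bromo-2,6-dimethoxyphenoxy)acetic acid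
Conditions: NaH (2.4 equiv), THF, 0 °C → reflux; then 1 M HCl
Reagents that add atoms: none
Why: Williamson ether synthesis in which the sodium phenoxide displaces bromide from sodium bromoacetate by SN2 at an unhindered primary carbon, which tolerates the two ortho methoxy groups.

**Step 6**
Reactants: 9 2-(4-bromo-2,6-dimethoxyphenoxy)acetic acid; 10 (R)-4-benzyloxazolidin-2-one
Product: 12 (R)-4-benzyl-3-[2-(4-bromo-2,6-dimethoxyphenoxy)acetyl]oxazolidin-2-one, via mixed pivalic anhydride 11 (not isolated)
Conditions: PivCl (1.05 equiv), Et3N (2.5 equiv), THF, −20 °C; then LiCl (1.1 equiv), 10, −20 °C → rt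
Reagents that add atoms: none
Why: N-acylation of the oxazolidinone through a mixed pivalic anhydride with LiCl/Et3N activation, in which attack goes to the less hindered aryloxyacetyl carbonyl of 11.

**Step 7**
Reactants: 13 vanillin
Product: 14 3-methoxy-4-(methoxymethoxy)benzaldehyde
Conditions: MOMCl (1.3 equiv), i-Pr2NEt (1.6 equiv), CH2Cl2, 0 °C → rt
Reagents that add atoms: chloromethyl methyl ether (MOMCl), COCCl
Why: Williamson-type O-alkylation of the acidic para-formyl phenol, which leaves the aldehyde untouched and installs a group stable to boron enolates, hydride, organolithium and fluoride.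

**Step 8**
Reactants: 12 (R)-4-benzyl-3-[2-(4-bromo-2,6-dimethoxyphenoxy)acetyl]oxazolidin-2-one; 14 3-methoxy-4-(methoxymethoxy)benzaldehyde
Product: 16 (R)-4-benzyl-3-[(2R,3S)-2-(4-bromo-2,6-dimethoxyphenoxy)-3-hydroxy-3-[3-methoxy-4-(methoxymethoxy)phenyl]propanoyl]oxazolidin-2-one, via Z dibutylboron enolate 15 (not isolated)
Conditions: Bu2BOTf (1.1 equiv), Et3N (1.3 equiv), CH2Cl2, −78 → 0 °C; 14, −78 → 0 °C; pH 7 buffer, MeOH, 30% H2O2, 0 °C
Reagents that add atoms: none
Why: Evans syn aldol in which soft enolisation gives Z enolate 15, which reacts through a chair Zimmerman–Traxler transition state on the face away from the benzyl group of the (R)-auxiliary, setting C8 as the target needs (2R here, 8S after reduction) and C7 as 3S (syn, threo), to be corrected in step 11.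

**Step 9**
Reactants: 16 syn aldol adduct
Product: 17 (1S,2S)-2-(4-bromo-2,6-dimethoxyphenoxy)-1-[3-methoxy-4-(methoxymethoxy)phenyl]propane-1,3-diol (threo)
Conditions: LiBH4 (2 equiv), MeOH (2 equiv), THF, 0 °C
Reagents that add atoms: none
Why: Reductive cleavage of the N-acyl oxazolidinone at the exocyclic carbonyl by LiBH4, run cold so that retro-aldol does not compete, which leaves both stereocentres and the aryl bromide intact and releases auxiliary 10 for recovery.

**Step 10**
Reactants: 17 threo diol
Product: 18 (1S,2S)-2-(4-bromo-2,6-dimethoxyphenoxy)-3-[(tert-butyldimethylsilyl)oxy]-1-[3-methoxy-4-(methoxymethoxy)phenyl]propan-1-ol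
Conditions: TBSCl (1.05 equiv), imidazole (2 equiv), CH2Cl2, 0 °C
Reagents that add atoms: tert-butyldimethylsilyl chloride, CC(C)(C)[Si](C)(C)Cl
Why: Sterically controlled silylation, in which the primary C9 hydroxyl should react far faster than the secondary benzylic one flanked by the aryl and aryloxy groups.

**Step 11**
Reactants: 18 threo C9-silyl ether
Product: 19 (1R,2S)-2-(4-bromo-2,6-dimethoxyphenoxy)-3-[(tert-butyldimethylsilyl)oxy]-1-[3-methoxy-4-(methoxymethoxy)phenyl]propyl 4-nitrobenzoate
Conditions: 4-nitrobenzoic acid (3 equiv), PPh3 (3 equiv), DIAD (3 equiv), toluene, −20 °C → rt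
Reagents that add atoms: 4-nitrobenzoic acid, O=C(O)c1ccc(cc1)[N+](=O)[O-]
Why: Mitsunobu inversion, known for beta-aryl ether carbinols of this type, in which 4-nitrobenzoate displaces the C7 alkoxyphosphonium group by SN2 (7S to 7R, threo to erythro), the acidic nucleophile and cold non-polar solvent hold back ionisation, and the C9 silyl ether cannot participate.

**Step 12**
Reactants: 19 erythro 4-nitrobenzoate
Product: 21 (1R,2S)-2-(4-bromo-2,6-dimethoxyphenoxy)-1-[3-methoxy-4-(methoxymethoxy)phenyl]propane-1,3-diol (erythro), via erythro silyl ether alcohol 20 (not isolated)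
Conditions: K2CO3 (0.3 equiv), MeOH–THF, rt; evaporate; TBAF (1.2 equiv), THF, rt
Reagents that add atoms: none
Why: Base-catalysed transesterification cleaves the acyl–oxygen bond so that C7 keeps its new configuration, and fluoride desilylation then frees the primary alcohol.

**Step 13**
Reactants: 21 erythro diol
Product: 22 (4R,5S)-5-(4-bromo-2,6-dimethoxyphenoxy)-4-[3-methoxy-4-(methoxymethoxy)phenyl]-2,2-dimethyl-1,3-dioxane (trans)
Conditions: 2,2-dimethoxypropane (5 equiv), PPTS (0.05 equiv), CH2Cl2, rt
Reagents that add atoms: 2,2-dimethoxypropane, COC(C)(C)OC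
Why: Acid-catalysed transketalisation, in which the erythro diol closes to the trans-4,5-disubstituted dioxane with aryl and aryloxy groups both equatorial, and PPTS is too weak to cleave the aryl MOM ether or ionise C7.

**Step 14**
Reactants: 22 acetonide aryl bromide; 23 ethynyltrimethylsilane
Product: 24 [[4-[[(4R,5S)-4-[3-methoxy-4-(methoxymethoxy)phenyl]-2,2-dimethyl-1,3-dioxan-5-yl]oxy]-3,5-dimethoxyphenyl]ethynyl]trimethylsilane
Conditions: 23 (1.5 equiv), Pd(PhCN)2Cl2 (3 mol %), [HP(t-Bu)3]BF4 (6 mol %), CuI (2 mol %), i-Pr2NH (2 equiv), 1,4-dioxane, rt → 45 °C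
Reagents that add atoms: none
Why: Sonogashira coupling in which the bulky electron-rich phosphine lets zerovalent palladium insert into the electron-rich but unhindered aryl bromide under mild conditions that the ketal and MOM ether tolerate.

**Step 15**
Reactants: 24 silylalkyne
Product: 25 (4R,5S)-5-(4-ethynyl-2,6-dimethoxyphenoxy)-4-[3-methoxy-4-(methoxymethoxy)phenyl]-2,2-dimethyl-1,3-dioxane
Conditions: K2CO3 (0.2 equiv), MeOH–THF 1:1, rt
Reagents that add atoms: none
Why: Methoxide-catalysed protiodesilylation of an alkynylsilane, a mild basic reaction to which every other group in the molecule is inert.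

**Step 16**
Reactants: 25 terminal alkyne
Product: 27 3-[4-[[(4R,5S)-4-[3-methoxy-4-(methoxymethoxy)phenyl]-2,2-dimethyl-1,3-dioxan-5-yl]oxy]-3,5-dimethoxyphenyl]prop-2-ynoic acid, via lithium acetylide 26 (not isolated)
Conditions: n-BuLi (1.05 equiv), THF, −78 °C; CO2 (dried gas), −78 → 0 °C; cold 0.5 M HCl to pH 2, EtOAc, 0 °C, immediate extraction
Reagents that add atoms: carbon dioxide, O=C=O
Why: Deprotonation of the terminal alkyne and carboxylation of the lithium acetylide with CO2, with a brief cold two-phase acidification so that the ketal survives.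

**Step 17**
Reactants: 27 arylpropiolic acid; 6 3,5-bis(methoxymethoxy)-2-(trimethylsilyl)phenyl trifluoromethanesulfonate
Product: 30 2-[4-[[(4R,5S)-4-[3-methoxy-4-(methoxymethoxy)phenyl]-2,2-dimethyl-1,3-dioxan-5-yl]oxy]-3,5-dimethoxyphenyl]-5,7-bis(methoxymethoxy)chromen-4-one, via 3,5-bis(methoxymethoxy)benzyne 28 (not isolated), via 2-hydroxyaryl ynone 29 (not isolated)
Conditions: 27, CsF (4 equiv), THF (0.02 M), rt, 15 min; 6 (1.5 equiv), sealed tube, 125 °C, 24 h; cool to rt, then Et2NH (5 equiv), 60 °C, 2 h
Reagents that add atoms: none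
Why: Fluoride removes the silyl group of 6 and triflate leaves to give aryne 28; the carboxylate of 27 adds through oxygen to the aryne carbon remote from the flanking methoxymethoxy group (future C8a), the aryl anion formed at the future C4a next to the C5 oxygen attacks the ester carbonyl, and the strained four-membered hemiketal alkoxide opens to the phenoxide of ynone 29, a net insertion into the acid C–O bond that makes O1–C8a and C4–C4a. The closest known reaction type is the fluoride-induced insertion of arynes into the C–O bond of carboxylic acids to give 2-hydroxyaryl ketones, which runs on to chromanones with acrylic acids and to flavones with arylpropiolic acids. Ring C, the only ring closed, forms by 6-endo-dig oxa-Michael addition of the C8a phenoxide to the ynone beta carbon (O1–C2), and the proton given up by the acid ends at C3. No stereocenter is made, and C7 and C8 sit in the base-stable trans-acetonide, which also leaves no free hydroxyl to trap the aryne. Three selectivities are needed: regiochemistry, secured by the inductive pull and ring distortion of the alkoxy group beside the triple bond; acyl shift ahead of protonation of the aryl anion, secured by hot dilute THF in which sparingly soluble CsF releases the aryne slowly; and 6-endo over 5-exo closure, secured by diethylamine, which turns leftover ynone into a beta-amino enone that can only close to the pyranone. The amine is added only after 6 is used up, because a free secondary amine would be N-arylated by the aryne faster than the carboxylate reacts.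

**Step 18**
Reactants: 30 flavone acetonide
Product: 31 2-[4-[[(1R,2S)-1,3-dihydroxy-1-[3-methoxy-4-(methoxymethoxy)phenyl]propan-2-yl]oxy]-3,5-dimethoxyphenyl]-5,7-bis(methoxymethoxy)chromen-4-one
Conditions: AcOH–H2O–THF 4:1:1, 25–30 °C
Reagents that add atoms: none
Why: Acid-catalysed ketal hydrolysis, in which the isopropylidene ketal ionises to a tertiary oxocarbenium ion far more easily than the formaldehyde-derived aryl MOM acetals, and any partial loss of the peri 5-O-MOM group would be harmless because the chelated 5-OH is inert in step 19 and converges in step 20.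

**Step 19**
Reactants: 31 C7,C9-diol; 32 p-coumaric acid
Product: 33 (7R,8S)-C9 (E)-4-hydroxycinnamate of 31 (C7-OH free, three MOM ethers retained)
Conditions: 32 (1.3 equiv), PPh3 (1.3 equiv), DIAD (1.3 equiv), THF, 0 °C → rt
Reagents that add atoms: none
Why: Mitsunobu esterification, known to work with unprotected hydroxycinnamic acids, in which the carboxylic acid is much more acidic than the only free phenol present and so is the sole nucleophile, and the primary C9 hydroxyl is activated ahead of the hindered C7 carbinol, whose configuration is therefore untouched.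

**Step 20**
Reactants: 33 tris-MOM ester
Product: 34 target CNP0264527.1
Conditions: 3 M aq HCl–THF 1:2, 35 °C, stopped at full conversion
Reagents that add atoms: none
Why: Acid-catalysed hydrolysis of the three aryl MOM acetals in an alcohol-free aqueous medium, mild enough that acetal cleavage should outrun ionisation at C7, ester hydrolysis and acyl shift, and free of any alcohol that could transesterify or etherify.

**Compound list**
1 | phloroglucinol | Oc1cc(O)cc(O)c1 | starting material
2 | 3,5-bis(methoxymethoxy)phenol | COCOc1cc(O)cc(OCOC)c1 | intermediate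
3 | 2-bromo-3,5-bis(methoxymethoxy)phenol | COCOc1cc(O)c(Br)c(OCOC)c1 | intermediate
4 | [2-bromo-3,5-bis(methoxymethoxy)phenoxy]trimethylsilane | COCOc1cc(O[Si](C)(C)C)c(Br)c(OCOC)c1 | intermediate
5 | lithium 3,5-bis(methoxymethoxy)-2-(trimethylsilyl)phenoxide | COCOc1cc([O-])c([Si](C)(C)C)c(OCOC)c1.[Li+] | intermediate
6 | 3,5-bis(methoxymethoxy)-2-(trimethylsilyl)phenyl trifluoromethanesulfonate | COCOc1cc(OCOC)c([Si](C)(C)C)c(OS(=O)(=O)C(F)(F)F)c1 | intermediate
7 | 4-bromo-2,6-dimethoxyphenol | COc1cc(Br)cc(OC)c1O | starting material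
8 | bromoacetic acid | OC(=O)CBr | starting material
9 | 2-(4-bromo-2,6-dimethoxyphenoxy)acetic acid | COc1cc(Br)cc(OC)c1OCC(=O)O | intermediate
10 | (R)-4-benzyloxazolidin-2-one | O=C1OC[C@@H](Cc2ccccc2)N1 | starting material
11 | 2-(4-bromo-2,6-dimethoxyphenoxy)acetic pivalic anhydride | COc1cc(Br)cc(OC)c1OCC(=O)OC(=O)C(C)(C)C | intermediate
12 | (R)-4-benzyl-3-[2-(4-bromo-2,6-dimethoxyphenoxy)acetyl]oxazolidin-2-one | COc1cc(Br)cc(OC)c1OCC(=O)N1[C@H](Cc2ccccc2)COC1=O | intermediate
13 | vanillin | COc1cc(C=O)ccc1O | starting material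
14 | 3-methoxy-4-(methoxymethoxy)benzaldehyde | COc1cc(C=O)ccc1OCOC | intermediate
15 | (Z)-dibutylboron enolate of 12 | COc1cc(Br)cc(OC)c1O/C=C(\OB(CCCC)CCCC)N1[C@H](Cc2ccccc2)COC1=O | intermediate
16 | (R)-4-benzyl-3-[(2R,3S)-2-(4-bromo-2,6-dimethoxyphenoxy)-3-hydroxy-3-[3-methoxy-4-(methoxymethoxy)phenyl]propanoyl]oxazolidin-2-one | COc1cc([C@H](O)[C@H](C(=O)N2[C@H](Cc3ccccc3)COC2=O)Oc2c(OC)cc(Br)cc2OC)ccc1OCOC | intermediate
17 | (1S,2S)-2-(4-bromo-2,6-dimethoxyphenoxy)-1-[3-methoxy-4-(methoxymethoxy)phenyl]propane-1,3-diol | COc1cc([C@H](O)[C@H](CO)Oc2c(OC)cc(Br)cc2OC)ccc1OCOC | intermediate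
18 | (1S,2S)-2-(4-bromo-2,6-dimethoxyphenoxy)-3-[(tert-butyldimethylsilyl)oxy]-1-[3-methoxy-4-(methoxymethoxy)phenyl]propan-1-ol | COc1cc([C@H](O)[C@H](CO[Si](C)(C)C(C)(C)C)Oc2c(OC)cc(Br)cc2OC)ccc1OCOC | intermediate
19 | (1R,2S)-2-(4-bromo-2,6-dimethoxyphenoxy)-3-[(tert-butyldimethylsilyl)oxy]-1-[3-methoxy-4-(methoxymethoxy)phenyl]propyl 4-nitrobenzoate | COc1cc([C@@H](OC(=O)c2ccc([N+](=O)[O-])cc2)[C@H](CO[Si](C)(C)C(C)(C)C)Oc2c(OC)cc(Br)cc2OC)ccc1OCOC | intermediate
20 | (1R,2S)-2-(4-bromo-2,6-dimethoxyphenoxy)-3-[(tert-butyldimethylsilyl)oxy]-1-[3-methoxy-4-(methoxymethoxy)phenyl]propan-1-ol | COc1cc([C@@H](O)[C@H](CO[Si](C)(C)C(C)(C)C)Oc2c(OC)cc(Br)cc2OC)ccc1OCOC | intermediate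
21 | (1R,2S)-2-(4-bromo-2,6-dimethoxyphenoxy)-1-[3-methoxy-4-(methoxymethoxy)phenyl]propane-1,3-diol | COc1cc([C@@H](O)[C@H](CO)Oc2c(OC)cc(Br)cc2OC)ccc1OCOC | intermediate
22 | (4R,5S)-5-(4-bromo-2,6-dimethoxyphenoxy)-4-[3-methoxy-4-(methoxymethoxy)phenyl]-2,2-dimethyl-1,3-dioxane | COc1cc([C@@H](OC(C)(C)OC2)[C@H]2Oc2c(OC)cc(Br)cc2OC)ccc1OCOC | intermediate
23 | ethynyltrimethylsilane | C#C[Si](C)(C)C | starting material
24 | [[4-[[(4R,5S)-4-[3-methoxy-4-(methoxymethoxy)phenyl]-2,2-dimethyl-1,3-dioxan-5-yl]oxy]-3,5-dimethoxyphenyl]ethynyl]trimethylsilane | COc1cc([C@@H](OC(C)(C)OC2)[C@H]2Oc2c(OC)cc(C#C[Si](C)(C)C)cc2OC)ccc1OCOC | intermediate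
25 | (4R,5S)-5-(4-ethynyl-2,6-dimethoxyphenoxy)-4-[3-methoxy-4-(methoxymethoxy)phenyl]-2,2-dimethyl-1,3-dioxane | COc1cc([C@@H](OC(C)(C)OC2)[C@H]2Oc2c(OC)cc(C#C)cc2OC)ccc1OCOC | intermediate
26 | lithium acetylide of 25 | COc1cc([C@@H](OC(C)(C)OC2)[C@H]2Oc2c(OC)cc(C#[C-])cc2OC)ccc1OCOC.[Li+] | intermediate
27 | 3-[4-[[(4R,5S)-4-[3-methoxy-4-(methoxymethoxy)phenyl]-2,2-dimethyl-1,3-dioxan-5-yl]oxy]-3,5-dimethoxyphenyl]prop-2-ynoic acid | COc1cc([C@@H](OC(C)(C)OC2)[C@H]2Oc2c(OC)cc(C#CC(=O)O)cc2OC)ccc1OCOC | intermediate
28 | 3,5-bis(methoxymethoxy)benzyne | COCOC1=CC(OCOC)=CC#C1 | intermediate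
29 | 1-[2-hydroxy-4,6-bis(methoxymethoxy)phenyl]-3-[4-[[(4R,5S)-4-[3-methoxy-4-(methoxymethoxy)phenyl]-2,2-dimethyl-1,3-dioxan-5-yl]oxy]-3,5-dimethoxyphenyl]prop-2-yn-1-one | COc1cc([C@@H](OC(C)(C)OC2)[C@H]2Oc2c(OC)cc(C#CC(=O)c3c(O)cc(OCOC)cc3OCOC)cc2OC)ccc1OCOC | intermediate
30 | 2-[4-[[(4R,5S)-4-[3-methoxy-4-(methoxymethoxy)phenyl]-2,2-dimethyl-1,3-dioxan-5-yl]oxy]-3,5-dimethoxyphenyl]-5,7-bis(methoxymethoxy)chromen-4-one | COc1cc([C@@H](OC(C)(C)OC2)[C@H]2Oc2c(OC)cc(-c3cc(=O)c4c(OCOC)cc(OCOC)cc4o3)cc2OC)ccc1OCOC | intermediate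
31 | 2-[4-[[(1R,2S)-1,3-dihydroxy-1-[3-methoxy-4-(methoxymethoxy)phenyl]propan-2-yl]oxy]-3,5-dimethoxyphenyl]-5,7-bis(methoxymethoxy)chromen-4-one | COc1cc([C@@H](O)[C@H](CO)Oc2c(OC)cc(-c3cc(=O)c4c(OCOC)cc(OCOC)cc4o3)cc2OC)ccc1OCOC | intermediate
32 | (E)-p-coumaric acid | O=C(O)/C=C/c1ccc(O)cc1 | starting material
33 | (7R,8S)-C9 (E)-4-hydroxycinnamate of 31 | COc1cc([C@@H](O)[C@H](COC(=O)/C=C/c2ccc(O)cc2)Oc2c(OC)cc(-c3cc(=O)c4c(OCOC)cc(OCOC)cc4o3)cc2OC)ccc1OCOC | intermediate
34 | CNP0264527.1 | COc1cc([C@@H](O)[C@H](COC(=O)/C=C/c2ccc(O)cc2)Oc2c(OC)cc(-c3cc(=O)c4c(O)cc(O)cc4o3)cc2OC)ccc1O | target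

**Step count**
- Total step count: 20.
- Longest linear sequence: 15 steps, from 7 through steps 5, 6 and 8–20.

**Steps most likely to fail**

1. **Step 17.**
   - What may go wrong: the aryl anion may be protonated before the acyl shift, which stops the sequence at simple O-arylation. The cesium propiolate may decarboxylate at 125 °C. The intermediate phenoxide may be arylated by a second aryne, the aryl anion may add to the alkyne instead of the carbonyl, or part of the ynone may close 5-exo.
   - Fallback (palladium-catalysed carbonylative annulation, known chemistry): it sets out from phenol 2 and terminal alkyne 25. Iodination of 2 (NIS, CH2Cl2, −78 → 0 °C) should give 2-iodo-3,5-bis(methoxymethoxy)phenol F1. Carbonylative Sonogashira coupling of F1 with 25 under CO (PdCl2(dppf), Et2NH, 60–100 °C) passes through the same ynone 29. The amine solvent steers 29 into 6-endo closure, and the fallback comes back to the route at flavone 30.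

2. **Step 11.**
   - What may go wrong: the alkoxyphosphonium salt may ionise at the electron-rich benzylic carbon, which would erode the inversion. Displacement next to the bulky aryloxy group may also be slow, which would favour elimination toward the enol ether.
   - Fallback (oxidation and chelation-controlled reduction): it sets out from 18. Dess–Martin periodinane in CH2Cl2 should give (S)-2-(4-bromo-2,6-dimethoxyphenoxy)-3-[(tert-butyldimethylsilyl)oxy]-1-[3-methoxy-4-(methoxymethoxy)phenyl]propan-1-one F2. Reduction with an ethereal stock solution of Zn(BH4)2 at −30 °C follows, with zinc bridging the carbonyl and the C8 aryloxy oxygen and hydride entering from the side of the C8 hydrogen (Cram chelate model). This should give erythro alcohol 20, where the fallback comes back to the route at the fluoride stage of step 12.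

3. **Step 20.**
   - What may go wrong: slow hydrolysis of the less activated MOM ethers may force long acid contact. That would bring ionisation at C7 (erosion of the erythro configuration), ester hydrolysis, or acyl shift from O9 to O7.
   - Fallback (acid step moved ahead of the esterification, so the ester never meets acid): it sets out from 30. Aqueous HCl in THF removes the acetonide and the three MOM ethers in one operation. The product is 2-[4-[[(1R,2S)-1,3-dihydroxy-1-(4-hydroxy-3-methoxyphenyl)propan-2-yl]oxy]-3,5-dimethoxyphenyl]-5,7-dihydroxychromen-4-one F3, which can be freed from any C7 epimer at this simpler stage by crystallisation or chromatography. Mitsunobu esterification of F3 with 32 follows (PPh3 and DIAD in slight excess only, THF–DMF, 0 °C). This reaction is known to pair an unprotected phenolic acid with the primary hydroxyl of a phenolic alcohol, and it comes back to the route at target 34.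

**Further compounds**
F1 | step 17 | 2-iodo-3,5-bis(methoxymethoxy)phenol | COCOc1cc(O)c(I)c(OCOC)c1
F2 | step 11 | (S)-2-(4-bromo-2,6-dimethoxyphenoxy)-3-[(tert-butyldimethylsilyl)oxy]-1-[3-methoxy-4-(methoxymethoxy)phenyl]propan-1-one | COc1cc(C(=O)[C@H](CO[Si](C)(C)C(C)(C)C)Oc2c(OC)cc(Br)cc2OC)ccc1OCOC
F3 | step 20 | 2-[4-[[(1R,2S)-1,3-dihydroxy-1-(4-hydroxy-3-methoxyphenyl)propan-2-yl]oxy]-3,5-dimethoxyphenyl]-5,7-dihydroxychromen-4-one | COc1cc([C@@H](O)[C@H](CO)Oc2c(OC)cc(-c3cc(=O)c4c(O)cc(O)cc4o3)cc2OC)ccc1O
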